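## Retrosynthetic overview

1. Feature: in the butenolide ring (O1, C2 lactone carbonyl, C3 enol carbon, C4 aryl-bearing carbon, C5 quaternary carbon), C3 and C4 are treated as the two carbons of an alkyne joining the C5 carbinol carbon to the C2 ester carbon. Placing the 4-oxyphenyl ring on C4 creates the ring alkene and brings the C5 oxygen next to the C2 ester.
2. Target 26 ⇐ desilylation and catalyst-controlled epoxidation of the prenyl alkene ⇐ enol 23 ⇐ C3–I to C3–OH (borylation, oxidation) ⇐ 3-iodo-4-aryl butenolide 21.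
3. 21 ⇐ ynoate 15 + arylcopper reagent from Grignard reagent 18 (C4–aryl and O1–C2 bonds, iodine on C3).
4. 15 ⇐ alkyne 12 ⇐ formyl dioxolanone 10 ⇐ pivalaldehyde acetal 8 of the aryl-lactic acid from 3-iodo-L-tyrosine (C5 set by self-regeneration of stereocentres; prenyl by Negishi coupling).
5. Ring order: dioxolanone auxiliary ring (step 2, opened in step 7), butenolide (step 11), oxirane (step 14).

Key step: step 11

Assumption: a free aryl-lactic acid phenol cannot be C-prenylated cleanly with prenyl bromide, so the prenyl group is introduced by cross-coupling at the iodine of commercial 3-iodo-L-tyrosine.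

Notation: TIPS = triisopropylsilyl, TIPSO = triisopropylsilyloxy, prenyl = 3-methylbut-2-enyl. Butenolide numbering (O1, C2 = lactone carbonyl, C3, C4, C5) is used in all names and in the text.

## Route

Step 1
Reactants: 1 3-iodo-L-tyrosine
Product: 2 (2S)-2-hydroxy-3-(4-hydroxy-3-iodophenyl)propanoic acid
Conditions: NaNO2, 1 M H2SO4, H2O, 0 °C → rt
Reagents that add atoms: water, O
Why: Diazotisation of the α-amino acid and substitution by water through the α-lactone (two inversions) should replace NH2 by OH with net retention, so the (S) centre of 1 is kept.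

Step 2
Reactants: 2 (2S)-2-hydroxy-3-(4-hydroxy-3-iodophenyl)propanoic acid; 3 pivalaldehyde
Product: 4 (2S,5S)-2-tert-butyl-5-(4-hydroxy-3-iodobenzyl)-1,3-dioxolan-4-one (cis)
Conditions: p-TsOH·H2O (cat.), H2SO4 (cat.), pentane, reflux, Dean–Stark; recrystallisation
Reagents that add atoms: none
Why: Acid-catalysed acetalisation of the α-hydroxy acid with pivalaldehyde (first stage of the self-regeneration of stereocentres) should favour the cis dioxolanone, in which the existing C5 centre sets the acetal carbon as (2S), and recrystallisation removes the trans isomer.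

Step 3
Reactants: 4 (2S,5S)-2-tert-butyl-5-(4-hydroxy-3-iodobenzyl)-1,3-dioxolan-4-one
Product: 5 (2S,5S)-2-tert-butyl-5-[3-iodo-4-(TIPSO)benzyl]-1,3-dioxolan-4-one
Conditions: TIPSOTf, 2,6-lutidine, CH2Cl2, 0 °C
Reagents that add atoms: triisopropylsilyl trifluoromethanesulfonate, CC(C)[Si](OS(=O)(=O)C(F)(F)F)(C(C)C)C(C)C
Why: Silyl ether formation at the phenol with a silyl triflate and a hindered pyridine base is fast at 0 °C and avoids nucleophilic amines that could open the acylal-type lactone.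

Step 4
Reactants: 5 (2S,5S)-2-tert-butyl-5-[3-iodo-4-(TIPSO)benzyl]-1,3-dioxolan-4-one; 6 prenyl bromide
Product: 8 (2S,5S)-2-tert-butyl-5-[3-prenyl-4-(TIPSO)benzyl]-1,3-dioxolan-4-one, via prenylzinc bromide 7 (not isolated)
Conditions: 6, Zn dust, LiCl, THF, rt; then 5, Pd(OAc)2 (cat.), 2-dicyclohexylphosphino-2′,6′-bis(dimethylamino)biphenyl (CPhos, cat.), THF, rt
Reagents that add atoms: zinc, [Zn] (kept only in 7)
Why: Negishi cross-coupling of the aryl iodide with an allylic zinc reagent, in which reductive elimination from the σ-prenylpalladium isomer bound at its primary carbon should give the linear prenyl arene, tolerates the lactone and the silyl ether because the organozinc is only weakly basic and nucleophilic.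

Step 5
Reactants: 8 (2S,5S)-2-tert-butyl-5-[3-prenyl-4-(TIPSO)benzyl]-1,3-dioxolan-4-one
Product: 10 (2S,4R)-2-tert-butyl-5-oxo-4-[3-prenyl-4-(TIPSO)benzyl]-1,3-dioxolane-4-carbaldehyde, via lithium enolate 9 (not isolated)
Conditions: LiN(i-Pr)2, THF, −78 °C; HCO2Et (excess), −78 °C; AcOH, −78 °C
Reagents that add atoms: ethyl formate, CCOC=O; lithium diisopropylamide, CC(C)N([Li])C(C)C (lithium kept only in 9)
Why: Claisen-type C-formylation of the dioxolanone lithium enolate, whose planar carbon is attacked on the face anti to the tert-butyl group at C2, puts the formyl group in the place of the former hydrogen and sets the new quaternary centre as (R) under control of the acetal centre (self-regeneration of stereocentres).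

Step 6
Reactants: 10 (2S,4R)-2-tert-butyl-5-oxo-4-[3-prenyl-4-(TIPSO)benzyl]-1,3-dioxolane-4-carbaldehyde
Product: 11 (2S,5R)-2-tert-butyl-5-ethynyl-5-[3-prenyl-4-(TIPSO)benzyl]-1,3-dioxolan-4-one
Conditions: (MeO)2P(O)CHN2, t-BuOK, THF, −78 °C → rt
Reagents that add atoms: dimethyl (diazomethyl)phosphonate, COP(=O)(OC)C=[N+]=[N-]
Why: Seyferth–Gilbert homologation of a non-enolisable aldehyde (addition of the diazophosphonate anion, loss of dimethyl phosphate and N2, 1,2-hydrogen shift of the alkylidene carbene) runs aprotically, so the terminal alkyne should form without methanolysis or deformylation and without touching the quaternary centre.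

Step 7
Reactants: 11 (2S,5R)-2-tert-butyl-5-ethynyl-5-[3-prenyl-4-(TIPSO)benzyl]-1,3-dioxolan-4-one
Product: 12 methyl (2R)-2-ethynyl-2-hydroxy-3-[3-prenyl-4-(TIPSO)phenyl]propanoate
Conditions: NaOMe (0.2 equiv), MeOH, 0 °C; aq. NH4Cl
Reagents that add atoms: methanol, CO
Why: Methoxide-mediated transesterification (acyl substitution) opens the activated dioxolanone to the methyl ester and a hemiacetal alkoxide that loses pivalaldehyde, and it is done before the methoxide-sensitive ynoate exists and does not involve the quaternary centre.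

Step 8
Reactants: 12 methyl (2R)-2-ethynyl-2-hydroxy-3-[3-prenyl-4-(TIPSO)phenyl]propanoate
Product: 15 dimethyl (4R)-4-hydroxy-4-[3-prenyl-4-(TIPSO)benzyl]pent-2-ynedioate, via O-silylated alkyne 13 (not isolated), via O-silylated ynoate 14 (not isolated)
Conditions: LiN(i-Pr)2 (1.0 equiv), THF, −78 °C; Me3SiCl (1.0 equiv), −78 → 0 °C; LiN(i-Pr)2 (1.1 equiv), −78 °C; ClCO2Me; then 1 M HCl, THF, rt
Reagents that add atoms: methyl chloroformate, COC(=O)Cl; chlorotrimethylsilane, C[Si](C)(C)Cl (silicon kept only in 13 and 14)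
Why: C-acylation of a lithium acetylide with methyl chloroformate, with the tertiary alkoxide first capped in the same flask as its trimethylsilyl ether so that only carbon is acylated, is followed by dilute acid that removes the labile tertiary trimethylsilyl ether and leaves the aryl TIPS ether.

Step 9
Reactants: 16 4-bromophenol
Product: 17 (4-bromophenoxy)triisopropylsilane
Conditions: TIPSCl, imidazole, DMF, rt
Reagents that add atoms: chlorotriisopropylsilane, CC(C)[Si](Cl)(C(C)C)C(C)C
Why: Standard silyl ether formation (silyl chloride, imidazole) protects the phenol so that the Grignard reagent can be made.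

Step 10
Reactants: 17 (4-bromophenoxy)triisopropylsilane
Product: 18 [4-(TIPSO)phenyl]magnesium bromide (THF solution, titrated)
Conditions: Mg turnings (activated with a crystal of iodine), THF, reflux → rt
Reagents that add atoms: magnesium, [Mg]
Why: Grignard reagent formation by direct magnesium insertion into the aryl bromide, to which the hindered aryl silyl ether is inert.

Step 11
Reactants: 15 dimethyl (4R)-4-hydroxy-4-[3-prenyl-4-(TIPSO)benzyl]pent-2-ynedioate; 18 [4-(TIPSO)phenyl]magnesium bromide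
Product: 21 methyl (5R)-3-iodo-2-oxo-5-[3-prenyl-4-(TIPSO)benzyl]-4-[4-(TIPSO)phenyl]-2,5-dihydrofuran-5-carboxylate, via alkenylcopper adduct 19 (not isolated), via open-chain iodo enoate 20 (not isolated)
Conditions: 18 (1.0 equiv), THF, −78 °C (alkoxide); then into ArCu·MgBr2 [18 (1.5 equiv) + CuBr·SMe2 (1.5 equiv)], THF, −78 → −40 °C; I2 in THF, −78 °C → rt; aq. Na2S2O3, NH4Cl
Reagents that add atoms: iodine, [I][I]; copper bromide–dimethyl sulfide complex (CuBr·SMe2), [Cu]Br.CSC (copper kept only in 19)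
Why: The reaction is a syn-carbocupration of an alkynoate followed by iodinolysis and lactonisation: the arylcopper reagent π-complexes the alkyne conjugated to the C2 ester and transfers its aryl group to C4, the carbon β to that ester, while copper ends on C3 on the same side (19), and iodine then replaces the C3–Cu bond with retention of the alkene geometry (20). The closest known reactions are the syn-addition of organocopper reagents to 2-alkynoates with electrophilic trapping of the α-cuprio enoate and the cuprate route from 4-hydroxy-2-alkynoates to butenolides. The butenolide ring closes by 5-exo-trig acyl substitution: because the addition is syn, the C5 alkoxide and the C2 ester are cis in 20, and on warming the alkoxide attacks the ester carbonyl and expels methoxide (O1–C2 bond). No stereocentre is formed, and C5, a fully substituted carbon set in step 5, cannot epimerise. The step needs aryl delivery to C4 and not C3, and it needs the syn geometry to survive until iodination; the first is secured because only the C2 ester is conjugated to the alkyne (the C5 ester is insulated by the quaternary carbon) and the linear alkyne leaves C4 open to the reagent, the second by using the monoarylcopper reagent in THF at −78 to −40 °C, below the temperature at which the α-cuprio enoate equilibrates through its copper allenoate, and any anti adduct cannot lactonise and is removed as an open-chain by-product.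

Step 12
Reactants: 21 methyl (5R)-3-iodo-2-oxo-5-[3-prenyl-4-(TIPSO)benzyl]-4-[4-(TIPSO)phenyl]-2,5-dihydrofuran-5-carboxylate
Product: 23 methyl (5R)-3-hydroxy-2-oxo-5-[3-prenyl-4-(TIPSO)benzyl]-4-[4-(TIPSO)phenyl]-2,5-dihydrofuran-5-carboxylate, via C3 pinacol boronate 22 (not isolated)
Conditions: B2pin2, PdCl2(dppf) (cat.), KOAc, 1,4-dioxane, 80 °C; then NaBO3·4H2O, THF–H2O, rt; aq. NaH2PO4
Reagents that add atoms: sodium perborate (NaBO3·4H2O), [Na+].[Na+].O[B-]1(O)OO[B-](O)(O)OO1; bis(pinacolato)diboron, CC1(C)OB(OC1(C)C)B1OC(C)(C)C(C)(C)O1 (boron kept only in 22)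
Why: Miyaura borylation of the alkenyl iodide (oxidative addition of zerovalent palladium into the C3–I bond, acetate-assisted transmetalation with B2pin2, reductive elimination) followed in the same flask by perborate oxidation of the C–B bond should give the enol, the stable tautomer of the α-keto lactone, while the isolated prenyl alkene is not touched.

Step 13
Reactants: 23 methyl (5R)-3-hydroxy-2-oxo-5-[3-prenyl-4-(TIPSO)benzyl]-4-[4-(TIPSO)phenyl]-2,5-dihydrofuran-5-carboxylate
Product: 24 methyl (5R)-2-oxo-5-[3-prenyl-4-(TIPSO)benzyl]-3-(TIPSO)-4-[4-(TIPSO)phenyl]-2,5-dihydrofuran-5-carboxylate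
Conditions: TIPSOTf, 2,6-lutidine, CH2Cl2, 0 °C
Reagents that add atoms: triisopropylsilyl trifluoromethanesulfonate, CC(C)[Si](OS(=O)(=O)C(F)(F)F)(C(C)C)C(C)C
Why: O-silylation of the enol (silyl enol ether formation) masks the acidic, electron-rich enol so that it is neither deprotonated nor oxidised under the basic dioxirane conditions of the next step.

Step 14
Reactants: 24 methyl (5R)-2-oxo-5-[3-prenyl-4-(TIPSO)benzyl]-3-(TIPSO)-4-[4-(TIPSO)phenyl]-2,5-dihydrofuran-5-carboxylate
Product: 25 methyl (5R)-5-{3-[((2R)-3,3-dimethyloxiran-2-yl)methyl]-4-(TIPSO)benzyl}-2-oxo-3-(TIPSO)-4-[4-(TIPSO)phenyl]-2,5-dihydrofuran-5-carboxylate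
Conditions: 1,2:4,5-di-O-isopropylidene-β-D-erythro-2,3-hexodiulo-2,6-pyranose (D-fructose-derived Shi ketone, 0.3 equiv), Oxone (2KHSO5·KHSO4·K2SO4), K2CO3, Bu4NHSO4 (cat.), aq. Na2B4O7/Na2EDTA buffer, MeCN–CH2(OMe)2, 0 °C
Reagents that add atoms: potassium peroxymonosulfate (KHSO5, from Oxone), [K+].[O-]S(=O)(=O)OO
Why: Shi asymmetric epoxidation, in which the chiral dioxirane from the D-fructose-derived ketone transfers oxygen through a spiro transition state to the trisubstituted prenyl alkene, should give the (R)-epoxide under catalyst control (the sense known for trisubstituted alkenes with this ketone), while the tetrasubstituted, conjugated and hindered ring alkene reacts far more slowly.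

Step 15
Reactants: 25 methyl (5R)-5-{3-[((2R)-3,3-dimethyloxiran-2-yl)methyl]-4-(TIPSO)benzyl}-2-oxo-3-(TIPSO)-4-[4-(TIPSO)phenyl]-2,5-dihydrofuran-5-carboxylate
Product: 26 methyl (5R)-5-{3-[((2R)-3,3-dimethyloxiran-2-yl)methyl]-4-hydroxybenzyl}-3-hydroxy-4-(4-hydroxyphenyl)-2-oxo-2,5-dihydrofuran-5-carboxylate (CNP0331593.1)
Conditions: Bu4NF, AcOH (1:1), THF, 0 °C; pH 7 buffer
Reagents that add atoms: none
Why: Fluoride-mediated desilylation of the three silyl ethers is buffered with acetic acid so that no phenoxide forms next to the epoxide, which it would otherwise open by 5-exo attack, and no stereocentre is touched.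

## Compound list

1 | 3-iodo-L-tyrosine | N[C@@H](Cc1ccc(O)c(I)c1)C(=O)O | starting material
2 | (2S)-2-hydroxy-3-(4-hydroxy-3-iodophenyl)propanoic acid | O[C@@H](Cc1ccc(O)c(I)c1)C(=O)O | intermediate
3 | pivalaldehyde | CC(C)(C)C=O | starting material
4 | (2S,5S)-2-tert-butyl-5-(4-hydroxy-3-iodobenzyl)-1,3-dioxolan-4-one | CC(C)(C)[C@H]1O[C@@H](Cc2ccc(O)c(I)c2)C(=O)O1 | intermediate
5 | (2S,5S)-2-tert-butyl-5-[3-iodo-4-(TIPSO)benzyl]-1,3-dioxolan-4-one | CC(C)(C)[C@H]1O[C@@H](Cc2ccc(O[Si](C(C)C)(C(C)C)C(C)C)c(I)c2)C(=O)O1 | intermediate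
6 | prenyl bromide | CC(C)=CCBr | starting material
7 | prenylzinc bromide | CC(C)=CC[Zn]Br | intermediate (not isolated)
8 | (2S,5S)-2-tert-butyl-5-[3-prenyl-4-(TIPSO)benzyl]-1,3-dioxolan-4-one | CC(C)(C)[C@H]1O[C@@H](Cc2ccc(O[Si](C(C)C)(C(C)C)C(C)C)c(CC=C(C)C)c2)C(=O)O1 | intermediate
9 | lithium enolate of 8 | CC(C)(C)[C@H]1OC(Cc2ccc(O[Si](C(C)C)(C(C)C)C(C)C)c(CC=C(C)C)c2)=C(O[Li])O1 | intermediate (not isolated)
10 | (2S,4R)-2-tert-butyl-5-oxo-4-[3-prenyl-4-(TIPSO)benzyl]-1,3-dioxolane-4-carbaldehyde | CC(C)(C)[C@H]1O[C@@](C=O)(Cc2ccc(O[Si](C(C)C)(C(C)C)C(C)C)c(CC=C(C)C)c2)C(=O)O1 | intermediate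
11 | (2S,5R)-2-tert-butyl-5-ethynyl-5-[3-prenyl-4-(TIPSO)benzyl]-1,3-dioxolan-4-one | CC(C)(C)[C@H]1O[C@@](C#C)(Cc2ccc(O[Si](C(C)C)(C(C)C)C(C)C)c(CC=C(C)C)c2)C(=O)O1 | intermediate
12 | methyl (2R)-2-ethynyl-2-hydroxy-3-[3-prenyl-4-(TIPSO)phenyl]propanoate | COC(=O)[C@](C#C)(Cc1ccc(O[Si](C(C)C)(C(C)C)C(C)C)c(CC=C(C)C)c1)O | intermediate
13 | methyl (2R)-2-ethynyl-3-[3-prenyl-4-(TIPSO)phenyl]-2-(trimethylsilyloxy)propanoate | COC(=O)[C@](C#C)(Cc1ccc(O[Si](C(C)C)(C(C)C)C(C)C)c(CC=C(C)C)c1)O[Si](C)(C)C | intermediate (not isolated)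
14 | dimethyl (4R)-4-[3-prenyl-4-(TIPSO)benzyl]-4-(trimethylsilyloxy)pent-2-ynedioate | COC(=O)[C@](C#CC(=O)OC)(Cc1ccc(O[Si](C(C)C)(C(C)C)C(C)C)c(CC=C(C)C)c1)O[Si](C)(C)C | intermediate (not isolated)
15 | dimethyl (4R)-4-hydroxy-4-[3-prenyl-4-(TIPSO)benzyl]pent-2-ynedioate | COC(=O)[C@](C#CC(=O)OC)(Cc1ccc(O[Si](C(C)C)(C(C)C)C(C)C)c(CC=C(C)C)c1)O | intermediate
16 | 4-bromophenol | Oc1ccc(Br)cc1 | starting material
17 | (4-bromophenoxy)triisopropylsilane | CC(C)[Si](Oc1ccc(Br)cc1)(C(C)C)C(C)C | intermediate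
18 | [4-(TIPSO)phenyl]magnesium bromide | CC(C)[Si](Oc1ccc([Mg]Br)cc1)(C(C)C)C(C)C | intermediate
19 | bromomagnesium alkoxide of dimethyl (2E,4R)-2-cuprio-4-hydroxy-4-[3-prenyl-4-(TIPSO)benzyl]-3-[4-(TIPSO)phenyl]pent-2-enedioate (aryl and copper cis) | COC(=O)/C([Cu])=C(\[C@](O[Mg]Br)(Cc1ccc(O[Si](C(C)C)(C(C)C)C(C)C)c(CC=C(C)C)c1)C(=O)OC)c1ccc(O[Si](C(C)C)(C(C)C)C(C)C)cc1 | intermediate (not isolated)
20 | bromomagnesium alkoxide of dimethyl (2E,4R)-4-hydroxy-2-iodo-4-[3-prenyl-4-(TIPSO)benzyl]-3-[4-(TIPSO)phenyl]pent-2-enedioate (C1 ester cis to C4) | COC(=O)/C(I)=C(\[C@](O[Mg]Br)(Cc1ccc(O[Si](C(C)C)(C(C)C)C(C)C)c(CC=C(C)C)c1)C(=O)OC)c1ccc(O[Si](C(C)C)(C(C)C)C(C)C)cc1 | intermediate (not isolated)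
21 | methyl (5R)-3-iodo-2-oxo-5-[3-prenyl-4-(TIPSO)benzyl]-4-[4-(TIPSO)phenyl]-2,5-dihydrofuran-5-carboxylate | COC(=O)[C@]1(Cc2ccc(O[Si](C(C)C)(C(C)C)C(C)C)c(CC=C(C)C)c2)OC(=O)C(I)=C1c1ccc(O[Si](C(C)C)(C(C)C)C(C)C)cc1 | intermediate
22 | C3 pinacol boronate corresponding to 21 | COC(=O)[C@]1(Cc2ccc(O[Si](C(C)C)(C(C)C)C(C)C)c(CC=C(C)C)c2)OC(=O)C(B3OC(C)(C)C(C)(C)O3)=C1c1ccc(O[Si](C(C)C)(C(C)C)C(C)C)cc1 | intermediate (not isolated)
23 | methyl (5R)-3-hydroxy-2-oxo-5-[3-prenyl-4-(TIPSO)benzyl]-4-[4-(TIPSO)phenyl]-2,5-dihydrofuran-5-carboxylate | COC(=O)[C@]1(Cc2ccc(O[Si](C(C)C)(C(C)C)C(C)C)c(CC=C(C)C)c2)OC(=O)C(O)=C1c1ccc(O[Si](C(C)C)(C(C)C)C(C)C)cc1 | intermediate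
24 | methyl (5R)-2-oxo-5-[3-prenyl-4-(TIPSO)benzyl]-3-(TIPSO)-4-[4-(TIPSO)phenyl]-2,5-dihydrofuran-5-carboxylate | COC(=O)[C@]1(Cc2ccc(O[Si](C(C)C)(C(C)C)C(C)C)c(CC=C(C)C)c2)OC(=O)C(O[Si](C(C)C)(C(C)C)C(C)C)=C1c1ccc(O[Si](C(C)C)(C(C)C)C(C)C)cc1 | intermediate
25 | methyl (5R)-5-{3-[((2R)-3,3-dimethyloxiran-2-yl)methyl]-4-(TIPSO)benzyl}-2-oxo-3-(TIPSO)-4-[4-(TIPSO)phenyl]-2,5-dihydrofuran-5-carboxylate | COC(=O)[C@]1(Cc2ccc(O[Si](C(C)C)(C(C)C)C(C)C)c(C[C@H]3OC3(C)C)c2)OC(=O)C(O[Si](C(C)C)(C(C)C)C(C)C)=C1c1ccc(O[Si](C(C)C)(C(C)C)C(C)C)cc1 | intermediate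
26 | methyl (5R)-5-{3-[((2R)-3,3-dimethyloxiran-2-yl)methyl]-4-hydroxybenzyl}-3-hydroxy-4-(4-hydroxyphenyl)-2-oxo-2,5-dihydrofuran-5-carboxylate (CNP0331593.1) | COC(=O)[C@]1(Cc2ccc(O)c(C[C@H]3OC3(C)C)c2)OC(=O)C(O)=C1c1ccc(O)cc1 | target

## Step count and risks

Total: 15 steps. Longest linear sequence: 13 steps (steps 1–8 and 11–15); steps 9 and 10 make the Grignard reagent 18.

Steps most likely to fail:

1. Step 11 (key step). The alkenylcopper 19 may lose its syn geometry through the copper allenoate before iodine reaches it, or the arylcopper reagent may be consumed by proton transfer before it adds next to the quaternary carbon. Either process leaves open-chain or C3-protonated material. Fallback, setting out from 15 and returning at 23 (it replaces steps 11 and 12): aryl transfer and C3 oxidation are separated. Copper-catalysed syn-hydroarylation of 15 with 4-(TIPSO)phenylboronic acid (Cu(OAc)2 cat., MeOH, rt) protonates the alkenylcopper at once, and the cis hydroxy ester lactonises to the 3-unsubstituted 4-aryl butenolide F1. Conjugate reduction with [(Ph3P)CuH]6 (PhMe, rt) should give the saturated lactone F2 (C4 epimers, of no consequence). Its potassium enolate (KN(SiMe3)2, THF, −78 °C) is hydroxylated with 2-(phenylsulfonyl)-3-phenyloxaziridine to the 3-hydroxy lactone F3. Dess–Martin oxidation gives the α-keto lactone, which enolises towards the aryl group and is 23.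

2. Step 5. The enolate 9 may be consumed by aldol addition to aldehyde already released from the formate adduct, or the adduct may revert on quenching, so that formylation stalls. Fallback, setting out from 8 (through 9) and returning at 10: the carbon is introduced at the alcohol oxidation level. Enolate 9 is treated with monomeric formaldehyde (from cracked paraformaldehyde, THF, −78 °C), again anti to the tert-butyl group, to give the hydroxymethyl dioxolanone F4. Dess–Martin oxidation (CH2Cl2, NaHCO3, rt) then gives 10.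

3. Step 12. Protodeiodination or homocoupling may outrun transmetalation at the hindered C3 position, or the α-boryl butenolide may protodeboronate before it is oxidised. Fallback, setting out from 21 and returning at 23: the C–B bond is made by halogen–metal exchange instead of palladium catalysis. i-PrMgCl·LiCl (THF, −78 °C) should give the ring alkenylmagnesium chloride F5, which cannot isomerise. B(OMe)3 traps it as the dimethyl boronate F6, and NaBO3·4H2O (THF–H2O, rt) oxidises this to 23.

Further compounds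
F1 | step 11 | methyl (5R)-2-oxo-5-[3-prenyl-4-(TIPSO)benzyl]-4-[4-(TIPSO)phenyl]-2,5-dihydrofuran-5-carboxylate | COC(=O)[C@]1(Cc2ccc(O[Si](C(C)C)(C(C)C)C(C)C)c(CC=C(C)C)c2)OC(=O)C=C1c1ccc(O[Si](C(C)C)(C(C)C)C(C)C)cc1
F2 | step 11 | methyl (5R)-2-oxo-5-[3-prenyl-4-(TIPSO)benzyl]-4-[4-(TIPSO)phenyl]tetrahydrofuran-5-carboxylate (C4 epimers) | COC(=O)[C@]1(Cc2ccc(O[Si](C(C)C)(C(C)C)C(C)C)c(CC=C(C)C)c2)OC(=O)CC1c1ccc(O[Si](C(C)C)(C(C)C)C(C)C)cc1
F3 | step 11 | methyl (5R)-3-hydroxy-2-oxo-5-[3-prenyl-4-(TIPSO)benzyl]-4-[4-(TIPSO)phenyl]tetrahydrofuran-5-carboxylate (C3 and C4 epimers) | COC(=O)[C@]1(Cc2ccc(O[Si](C(C)C)(C(C)C)C(C)C)c(CC=C(C)C)c2)OC(=O)C(O)C1c1ccc(O[Si](C(C)C)(C(C)C)C(C)C)cc1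
F4 | step 5 | (2S,5R)-2-tert-butyl-5-(hydroxymethyl)-5-[3-prenyl-4-(TIPSO)benzyl]-1,3-dioxolan-4-one | CC(C)(C)[C@H]1O[C@@](CO)(Cc2ccc(O[Si](C(C)C)(C(C)C)C(C)C)c(CC=C(C)C)c2)C(=O)O1
F5 | step 12 | C3 alkenylmagnesium chloride corresponding to 21 | COC(=O)[C@]1(Cc2ccc(O[Si](C(C)C)(C(C)C)C(C)C)c(CC=C(C)C)c2)OC(=O)C([Mg]Cl)=C1c1ccc(O[Si](C(C)C)(C(C)C)C(C)C)cc1
F6 | step 12 | C3 dimethyl boronate corresponding to 21 | COC(=O)[C@]1(Cc2ccc(O[Si](C(C)C)(C(C)C)C(C)C)c(CC=C(C)C)c2)OC(=O)C(B(OC)OC)=C1c1ccc(O[Si](C(C)C)(C(C)C)C(C)C)cc1
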